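## Retrosynthetic overview

1. Target 19 ⇐ hexa-MOM ether 18 (global deprotection). The pyranone ring of the flavonol ⇐ aldehyde 16 + acetophenone 4 (Claisen–Schmidt, then Algar–Flynn–Oyamada).
2. Cyclohexene 16 ⇐ vinylcyclobutane 15: Sc(III)-triggered heterolysis of the C(acyl)–C(quaternary) bond and reclosure at the far allyl terminus (4 → 6 ring expansion; sets C3 and C4, carries C5).
3. Cyclobutane 15 ⇐ chalcone 9 + aryl diene 14 by enantioselective crossed [2+2] photocycloaddition (sets the aryl-bearing carbon).
4. 9 ⇐ 4 + 8; 14 ⇐ 8 + prenal 10 (directed metalation, dehydration); 4 and 8 ⇐ resorcinol 1 with acetic acid 2 or DMF 5.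
5. Ring order: cyclobutane → cyclohexene → pyranone.

Assumption: step 8 is written for the PyBox antipode that gives the (1R,4S)-cyclobutane (both antipodes are equally available), and only discrete in-flask stages are numbered, not radicals or ion pairs.

Ring numbering used in the text: C1 (methyl-bearing) = C2, C3 (aryl of the flavonol unit), C4 (aroyl), C5 (2,4-dioxygenated aryl), C6 (CH2). The target is 3R,4R,5S, all-trans.

## Route

Step 1
Reactants: 1 resorcinol; 2 acetic acid
Product: 3 1-(2,4-dihydroxyphenyl)ethan-1-one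
Conditions: ZnCl2, AcOH (neat), 145 °C
Reagents that add atoms: none
Why: Nencki (Friedel–Crafts) C-acylation at C4 of resorcinol, the position ortho/para to both hydroxyls, stops at the mono-ketone because the product is deactivated.

Step 2
Reactants: 3 1-(2,4-dihydroxyphenyl)ethan-1-one
Product: 4 1-[2-hydroxy-4-(methoxymethoxy)phenyl]ethan-1-one
Conditions: MOMCl (1.1 equiv), K2CO3, acetone, 0 °C → rt
Reagents that add atoms: chloromethyl methyl ether (MOMCl), COCCl
Why: Williamson-type O-alkylation in which only the 4-OH reacts, because the 2-OH is held in a hydrogen bond to the carbonyl.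

Step 3
Reactants: 1 resorcinol; 5 N,N-dimethylformamide
Product: 7 2,4-dihydroxybenzaldehyde, via iminium salt 6 (not isolated)
Conditions: POCl3, DMF, MeCN, –15 → 25 °C; then H2O, 50 °C
Reagents that add atoms: water, O
Why: Vilsmeier–Haack formylation at the activated C4 position gives the aryl iminium salt, which water hydrolyses to the aldehyde.

Step 4
Reactants: 7 2,4-dihydroxybenzaldehyde
Product: 8 2,4-bis(methoxymethoxy)benzaldehyde
Conditions: MOMCl (3 equiv), i-Pr2NEt, CH2Cl2, 0 °C → rt
Reagents that add atoms: chloromethyl methyl ether (MOMCl), COCCl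
Why: Exhaustive O-alkylation with excess reagent and a soluble amine base also captures the hydrogen-bonded 2-OH.

Step 5
Reactants: 4 1-[2-hydroxy-4-(methoxymethoxy)phenyl]ethan-1-one; 8 2,4-bis(methoxymethoxy)benzaldehyde
Product: 9 (E)-3-[2,4-bis(methoxymethoxy)phenyl]-1-[2-hydroxy-4-(methoxymethoxy)phenyl]prop-2-en-1-one
Conditions: KOH, EtOH/H2O, rt
Reagents that add atoms: none
Why: Claisen–Schmidt aldol condensation of the methyl ketone enolate with the non-enolisable aldehyde; E1cB dehydration gives the E-chalcone and the acetal protecting groups are base-stable.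

Step 6
Reactants: 8 2,4-bis(methoxymethoxy)benzaldehyde; 10 3-methylbut-2-enal (prenal)
Product: 13 3-(1-hydroxy-3-methylbut-2-en-1-yl)-2,4-bis(methoxymethoxy)benzaldehyde (racemic carbinol), via lithium amino alkoxide 11 (not isolated), via C3-aryllithium 12 (not isolated)
Conditions: lithium 4-methylpiperazin-1-ide (N-methylpiperazine + n-BuLi), THF, –20 °C; n-BuLi, –20 → 0 °C; 10, –78 °C; aq. pH 7 buffer
Reagents that add atoms: none
Why: In situ α-amino alkoxide protection of the aldehyde followed by directed ortho-metalation at C3, the site flanked by two OMOM groups; the aryllithium adds 1,2 to the β,β-disubstituted enal and aqueous work-up releases the aldehyde (the carbinol centre is erased in step 7).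

Step 7
Reactants: 13 3-(1-hydroxy-3-methylbut-2-en-1-yl)-2,4-bis(methoxymethoxy)benzaldehyde
Product: 14 2,4-bis(methoxymethoxy)-3-[(1E)-3-methylbuta-1,3-dien-1-yl]benzaldehyde
Conditions: MsCl, Et3N, CH2Cl2, 0 → 40 °C
Reagents that add atoms: none
Why: Mesylation of the benzylic, allylic alcohol and 1,4-elimination (loss of a methyl proton from the allyl cation/allylic mesylate) gives the conjugated E-diene; the basic medium prevents acid-mediated chromene formation.

Step 8
Reactants: 9 (E)-3-[2,4-bis(methoxymethoxy)phenyl]-1-[2-hydroxy-4-(methoxymethoxy)phenyl]prop-2-en-1-one; 14 2,4-bis(methoxymethoxy)-3-[(1E)-3-methylbuta-1,3-dien-1-yl]benzaldehyde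
Product: 15 [(1R,4S)-4-[2,4-bis(methoxymethoxy)phenyl]-2-{(E)-2-[3-formyl-2,6-bis(methoxymethoxy)phenyl]ethenyl}-2-methylcyclobutyl][2-hydroxy-4-(methoxymethoxy)phenyl]methanone (acyl and aryl trans; mixture of epimers at the quaternary C2)
Conditions: Sc(OTf)3 (10 mol%), t-Bu-PyBox (15 mol%, antipode chosen to give the (1R,4S)-cyclobutane), Ru(bpy)3(PF6)2 (2.5 mol%), 14 (3 equiv), i-PrOAc/MeCN 3:1, blue LEDs, rt, degassed
Reagents that add atoms: none
Why: Lewis-acid-catalysed triplet-sensitised crossed [2+2] photocycloaddition: only the Sc(III)–PyBox chelate of the 2'-hydroxychalcone is sensitised by the Ru complex, its β-carbon adds to the CH2 terminus of the diene, and the allyl/α-acyl 1,4-biradical closes to the trans cyclobutane; the ligand shields one enone face and so sets the aryl-bearing carbon (S, future C5), while the quaternary epimers are erased in step 9.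

Step 9
Reactants: 15 the vinylcyclobutyl ketone (both C2 epimers)
Product: 16 3-{(1R,5S,6R)-6-[2-hydroxy-4-(methoxymethoxy)benzoyl]-5-[2,4-bis(methoxymethoxy)phenyl]-3-methylcyclohex-2-en-1-yl}-2,4-bis(methoxymethoxy)benzaldehyde
Conditions: Sc(OTf)3 (20 mol%), 2,6-di-tert-butylpyridine (30 mol%), CH2Cl2, –20 → 25 °C
Reagents that add atoms: none
Why: Proposed new method: Sc(III) binds the 2-hydroxyaryl ketone as a six-membered O,O-chelate, which makes the acyl-bearing carbon an enolate leaving group of malonate-like quality, so the strained bond to the tertiary, allylic quaternary carbon ionises heterolytically to a scandium enolate/1-methyl-3-arylallyl cation pair (a stepwise ionic path, not a concerted shift); the enolate carbon then closes on the far allyl terminus through a chair-like six-membered transition state with both aryl groups and the aroyl group pseudo-equatorial, which sets C3 (R) and C4 (R) all-trans relative to the untouched C5 (S), both epimers of 15 converge, and loss of about 26 kcal/mol of ring strain drives the expansion; the closest known reaction types are the Sc(OTf)3-catalysed ring opening/annulation of donor–acceptor cyclobutane-1,1-diesters and the thermal or alkoxide-accelerated vinylcyclobutane-to-cyclohexene rearrangement.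

Step 10
Reactants: 16 the cyclohexenyl benzaldehyde; 4 1-[2-hydroxy-4-(methoxymethoxy)phenyl]ethan-1-one
Product: 18 2-{3-[(1R,5S,6R)-6-[2-hydroxy-4-(methoxymethoxy)benzoyl]-5-[2,4-bis(methoxymethoxy)phenyl]-3-methylcyclohex-2-en-1-yl]-2,4-bis(methoxymethoxy)phenyl}-3-hydroxy-7-(methoxymethoxy)-4H-chromen-4-one, via chalcone 17 (not isolated)
Conditions: KOH, EtOH/H2O, rt; then 30% H2O2, 0 °C → rt
Reagents that add atoms: hydrogen peroxide, OO
Why: One-pot Claisen–Schmidt condensation and Algar–Flynn–Oyamada oxidative cyclisation (no 6'-substituent, so flavonol forms and not aurone); the isolated trisubstituted alkene is inert to alkaline peroxide and C4, the only base-labile centre, already has the thermodynamic all-equatorial configuration.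

Step 11
Reactants: 18 the hexa-MOM flavonol
Product: 19 2-{3-[(1R,5S,6R)-6-(2,4-dihydroxybenzoyl)-5-(2,4-dihydroxyphenyl)-3-methylcyclohex-2-en-1-yl]-2,4-dihydroxyphenyl}-3,7-dihydroxy-4H-chromen-4-one (target)
Conditions: HCl (1.25 M in MeOH), 30 °C, Ar
Reagents that add atoms: none
Why: Acid-catalysed transacetalisation moves all six aryl MOM groups to methanol under conditions too mild to protonate the trisubstituted alkene, and no stereocentre is epimerisable under acid.

## Compound list

1 | resorcinol | Oc1cccc(O)c1 | starting material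
2 | acetic acid | CC(=O)O | starting material
3 | 1-(2,4-dihydroxyphenyl)ethan-1-one | CC(=O)c1ccc(O)cc1O | intermediate
4 | 1-[2-hydroxy-4-(methoxymethoxy)phenyl]ethan-1-one | CC(=O)c1ccc(OCOC)cc1O | intermediate
5 | N,N-dimethylformamide | CN(C)C=O | starting material
6 | (2,4-dihydroxybenzylidene)dimethyliminium dichlorophosphate | C[N+](C)=Cc1ccc(O)cc1O.[O-]P(Cl)(Cl)=O | intermediate (not isolated)
7 | 2,4-dihydroxybenzaldehyde | O=Cc1ccc(O)cc1O | intermediate
8 | 2,4-bis(methoxymethoxy)benzaldehyde | O=Cc1ccc(OCOC)cc1OCOC | intermediate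
9 | (E)-3-[2,4-bis(methoxymethoxy)phenyl]-1-[2-hydroxy-4-(methoxymethoxy)phenyl]prop-2-en-1-one | O=C(/C=C/c1ccc(OCOC)cc1OCOC)c1ccc(OCOC)cc1O | intermediate
10 | 3-methylbut-2-enal | CC(C)=CC=O | starting material
11 | lithium [2,4-bis(methoxymethoxy)phenyl](4-methylpiperazin-1-yl)methanolate | [Li]OC(N1CCN(C)CC1)c1ccc(OCOC)cc1OCOC | intermediate (not isolated)
12 | 3-lithio derivative of 11 | [Li]OC(N1CCN(C)CC1)c1ccc(OCOC)c([Li])c1OCOC | intermediate (not isolated)
13 | 3-(1-hydroxy-3-methylbut-2-en-1-yl)-2,4-bis(methoxymethoxy)benzaldehyde | O=Cc1ccc(OCOC)c(C(O)C=C(C)C)c1OCOC | intermediate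
14 | 2,4-bis(methoxymethoxy)-3-[(1E)-3-methylbuta-1,3-dien-1-yl]benzaldehyde | O=Cc1ccc(OCOC)c(/C=C/C(C)=C)c1OCOC | intermediate
15 | [(1R,4S)-4-[2,4-bis(methoxymethoxy)phenyl]-2-{(E)-2-[3-formyl-2,6-bis(methoxymethoxy)phenyl]ethenyl}-2-methylcyclobutyl][2-hydroxy-4-(methoxymethoxy)phenyl]methanone, C2 epimer mixture | CC1(/C=C/c2c(OCOC)ccc(C=O)c2OCOC)[C@H](C(=O)c2ccc(OCOC)cc2O)[C@@H](c2ccc(OCOC)cc2OCOC)C1 | intermediate
16 | 3-{(1R,5S,6R)-6-[2-hydroxy-4-(methoxymethoxy)benzoyl]-5-[2,4-bis(methoxymethoxy)phenyl]-3-methylcyclohex-2-en-1-yl}-2,4-bis(methoxymethoxy)benzaldehyde | CC1=C[C@@H](c2c(OCOC)ccc(C=O)c2OCOC)[C@H](C(=O)c2ccc(OCOC)cc2O)[C@@H](c2ccc(OCOC)cc2OCOC)C1 | intermediate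
17 | (E)-chalcone from 16 and 4: 1-[2-hydroxy-4-(methoxymethoxy)phenyl]-3-{3-[(1R,5S,6R)-cyclohexenyl unit of 16]-2,4-bis(methoxymethoxy)phenyl}prop-2-en-1-one | CC1=C[C@@H](c2c(OCOC)ccc(/C=C/C(=O)c3ccc(OCOC)cc3O)c2OCOC)[C@H](C(=O)c2ccc(OCOC)cc2O)[C@@H](c2ccc(OCOC)cc2OCOC)C1 | intermediate (not isolated)
18 | 2-{3-[(1R,5S,6R)-6-[2-hydroxy-4-(methoxymethoxy)benzoyl]-5-[2,4-bis(methoxymethoxy)phenyl]-3-methylcyclohex-2-en-1-yl]-2,4-bis(methoxymethoxy)phenyl}-3-hydroxy-7-(methoxymethoxy)-4H-chromen-4-one | CC1=C[C@@H](c2c(OCOC)ccc(-c3oc4cc(OCOC)ccc4c(=O)c3O)c2OCOC)[C@H](C(=O)c2ccc(OCOC)cc2O)[C@@H](c2ccc(OCOC)cc2OCOC)C1 | intermediate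
19 | 2-{3-[(1R,5S,6R)-6-(2,4-dihydroxybenzoyl)-5-(2,4-dihydroxyphenyl)-3-methylcyclohex-2-en-1-yl]-2,4-dihydroxyphenyl}-3,7-dihydroxy-4H-chromen-4-one | CC1=C[C@@H](c2c(O)ccc(-c3oc4cc(O)ccc4c(=O)c3O)c2O)[C@H](C(=O)c2ccc(O)cc2O)[C@@H](c2ccc(O)cc2O)C1 | target

## Step count and risks

Total step count: 11.
Longest linear sequence: 8 steps (1 → 7 → 8 → 13 → 14 → 15 → 16 → 18 → 19; steps 3, 4, 6, 7, 8, 9, 10, 11).

Three steps most likely to fail:

**Step 8 (enantioselective [2+2]).** The aryl-conjugated diene 14 may react at the wrong alkene, quench the sensitiser or give regioisomers. The fallback sets out from 9 (with 8 as the source of the arene) and returns to the route at 15. Chalcone 9 is photocycloadded under the same chiral Sc/Ru conditions to isoprene (commercial, five heavy atoms), a simple 2-substituted diene of the kind this reaction is established for. This gives [(1R,4S)-4-[2,4-bis(methoxymethoxy)phenyl]-2-ethenyl-2-methylcyclobutyl][2-hydroxy-4-(methoxymethoxy)phenyl]methanone F1. In parallel 8 is metalated as in step 6 and quenched with iodine to give 3-iodo-2,4-bis(methoxymethoxy)benzaldehyde F2. A Mizoroki–Heck coupling of F1 with F2 (Pd(OAc)2, P(o-tol)3, Et3N, DMF, 80 °C) then attaches the aryl group to the vinyl terminus; β-hydride elimination is only possible away from the quaternary carbon, so the E-alkene 15 results.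

**Step 9 (proposed ring expansion).** The C–C ionisation may not occur at a temperature the MOM acetals tolerate. The ion pair may also fragment to 9 + 14, which would erode ee, or close with the wrong C3 configuration. The fallback uses known chemistry; it sets out from 9 and 14 and returns at 16. A stoichiometric chiral boron Lewis acid (VANOL antipode matched to the 5S series, BH3·THF, AcOH, THF, rt) chelates the 2'-hydroxychalcone and promotes its established asymmetric Diels–Alder reaction with the aryl diene. The all-trans (exo) adduct 16 is separated from its cis,trans diastereomer by chromatography. This fallback makes no compound outside the list (F0).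

**Step 11 (global deprotection).** Six acetals must be cleaved in the presence of a trisubstituted alkene flanked by ortho-phenols, so acid-induced cyclic ether formation is the danger. The fallback sets out from 18 and returns at 19 without Brønsted acid. TMSOTf/2,2'-bipyridyl in MeCN at 0 °C exchanges each aryl MOM group for a silyl group and silylates the two free hydroxyls, giving the octakis(trimethylsilyl) ether of 19 F3. F3 is then hydrolysed with water/MeOH at rt to 19.

Further compounds
F1 | step 8 | [(1R,4S)-4-[2,4-bis(methoxymethoxy)phenyl]-2-ethenyl-2-methylcyclobutyl][2-hydroxy-4-(methoxymethoxy)phenyl]methanone (C2 epimers) | CC1(C=C)[C@H](C(=O)c2ccc(OCOC)cc2O)[C@@H](c2ccc(OCOC)cc2OCOC)C1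
F2 | step 8 | 3-iodo-2,4-bis(methoxymethoxy)benzaldehyde | O=Cc1ccc(OCOC)c(I)c1OCOC
F0 | step 9 | none | none
F3 | step 11 | octakis(trimethylsilyl) ether of 19 | CC1=C[C@@H](c2c(O[Si](C)(C)C)ccc(-c3oc4cc(O[Si](C)(C)C)ccc4c(=O)c3O[Si](C)(C)C)c2O[Si](C)(C)C)[C@H](C(=O)c2ccc(O[Si](C)(C)C)cc2O[Si](C)(C)C)[C@@H](c2ccc(O[Si](C)(C)C)cc2O[Si](C)(C)C)C1
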